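**Retrosynthetic overview**

1. Numbering: lactone O1, C2(=O), C3, C4, C5; ring A is the 3-hydroxy-4-methoxyphenyl ring of the C3 benzyl group, ring B the 3,4-dimethoxyphenyl ring of the C4 benzyl group. Target 17 ⇐ benzyl ether 16 (O-debenzylation) ⇐ C3 ester 13 (dealkoxycarbonylation, C3 re-set trans to C4).
2. Feature used: the CH2 joining C4 to ring B lies γ to the lactone carbonyl C2 by way of C3, the homo-Michael position. It is therefore taken as the CH2 of a cyclopropane fused across C3–C4, and ring B as the nucleophile.
3. Key disconnections, both made in one flask: ring B–CH2 (aryl Grignard/CuI on cyclopropane lactone 6) and C3–CH2 of the ring A benzyl group (released enolate plus benzylic bromide 11).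
4. 6 ⇐ diethyl malonate + (R)-epichlorohydrin, which supplies the C4 stereocentre; Grignard 8 ⇐ 4-bromoveratrole; bromide 11 ⇐ O-benzylisovanillin.
5. Ring order: cyclopropane and γ-lactone are formed together in step 1; the cyclopropane is opened in step 5; no ring is closed afterwards (both arenes are bought).

Key step: step 5

Assumption: in step 1 the malonate anion is taken to open the epoxide of 2 at its CH2 before chloride is lost, the course by which (R)-epichlorohydrin gives the (1S,5R) lactone; 7 and 9 are bought.

**Route**

Step 1
Reactants: 1 diethyl malonate; 2 (R)-epichlorohydrin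
Product: 6 ethyl (1S,5R)-2-oxo-3-oxabicyclo[3.1.0]hexane-1-carboxylate, via chlorohydrin alkoxide 3 (not isolated), via epoxy malonate 4 (not isolated), via cyclopropylmethoxide diester 5 (not isolated)
Conditions: NaOEt (1.0 equiv), EtOH, rt then reflux; distillation
Reagents that add atoms: none
Why: Tandem alkylation–cyclopropanation–lactonisation in which the sodiomalonate opens the epoxide at its CH2, alkoxide 3 closes the transposed epoxide 4 with loss of chloride, the re-formed malonate anion opens 4 at the stereogenic carbon by 3-exo-tet attack with inversion to give 5, and the alkoxide lactonises onto the cis ester, so that C5 of 6 comes from the epoxide carbon of 2 and C1 follows from the obligatory cis ring fusion.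

Step 2
Reactants: 7 4-bromoveratrole
Product: 8 3,4-dimethoxyphenylmagnesium bromide (titrated THF solution, used directly)
Conditions: Mg turnings, I2 (cat.), THF, gentle reflux then rt
Reagents that add atoms: magnesium, [Mg]
Why: Grignard formation by insertion of magnesium into the aryl C–Br bond, to which the two methoxy groups are inert.

Step 3
Reactants: 9 3-benzyloxy-4-methoxybenzaldehyde
Product: 10 (3-benzyloxy-4-methoxyphenyl)methanol
Conditions: NaBH4, MeOH, 0 °C → rt
Reagents that add atoms: none
Why: Borohydride reduction of an aromatic aldehyde to the benzylic alcohol, leaving the benzyl and methyl ethers untouched.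

Step 4
Reactants: 10 (3-benzyloxy-4-methoxyphenyl)methanol
Product: 11 3-benzyloxy-4-methoxybenzyl bromide
Conditions: PBr3 (0.4 equiv), Et2O, 0 °C; used promptly
Reagents that add atoms: phosphorus tribromide, BrP(Br)Br
Why: Conversion of a benzylic alcohol into the bromide with PBr3 through a phosphite ester and SN2 displacement by bromide, the short cold contact keeping the aryl benzyl ether intact.

Step 5
Reactants: 6 ethyl (1S,5R)-2-oxo-3-oxabicyclo[3.1.0]hexane-1-carboxylate; 8 3,4-dimethoxyphenylmagnesium bromide; 11 3-benzyloxy-4-methoxybenzyl bromide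
Product: 13 ethyl (3R,4R)-3-[3-(benzyloxy)-4-methoxybenzyl]-4-(3,4-dimethoxybenzyl)-2-oxotetrahydrofuran-3-carboxylate, via bromomagnesium enolate 12 (not isolated)
Conditions: 6, CuI (0.2 equiv), THF, −30 °C; 8 (1.15 equiv), −30 → 0 °C; then DMPU, 11 (1.4 equiv), Bu4NI (cat.), 0 → 40 °C; aq. NH4Cl
Reagents that add atoms: none
Why: Grignard 8 and CuI give an arylcopper species that attacks the cyclopropane CH2 (C6) of 6 at the rear of the C1–C6 bond in an SN2-like homoconjugate addition, the doubly carbonyl-stabilised C1 leaving as the chelated bromomagnesium enolate 12, which is then C-benzylated in the same flask by the electron-rich benzylic bromide 11 once DMPU has loosened the magnesium chelate. The closest known reactions are the CuI-catalysed Grignard opening of this bicyclic lactone and of cyclopropane-1,1-diesters, the alkylation of 2-oxotetrahydrofuran-3-carboxylate enolates, and tandem conjugate addition–enolate alkylation; here the two events are run in sequence without isolating 12. No ring is closed: the three-membered ring opens and the γ-lactone is carried through intact. C4 of 13 is C5 of 6, which is not a reacting centre and keeps the configuration set from the epoxide; the new quaternary C3 is set by substrate control, the bromide approaching the enolate face anti to the C4 3,4-dimethoxybenzyl group, and either outcome is acceptable because C3 is re-set in step 6. The step needs attack at the cyclopropane CH2 and not at the ring-fusion CH or at a carbonyl, which the primary carbon, the copper catalysis and the low temperature secure, and it needs C- over O-alkylation, which the soft malonate-type enolate and the benzylic bromide favour. Only a small excess of 8 is used so that copper-mediated coupling of leftover Grignard reagent with 11 consumes little bromide.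

Step 6
Reactants: 13 ethyl (3R,4R)-3-[3-(benzyloxy)-4-methoxybenzyl]-4-(3,4-dimethoxybenzyl)-2-oxotetrahydrofuran-3-carboxylate
Product: 16 (3R,4R)-3-[3-(benzyloxy)-4-methoxybenzyl]-4-(3,4-dimethoxybenzyl)dihydrofuran-2(3H)-one, via lithium carboxylate 14 (not isolated), via lithium lactone enolate 15 (not isolated)
Conditions: LiCl (3 equiv), H2O (2 equiv), DMSO, 150 °C; then DBU (0.2 equiv), PhMe, 80 °C
Reagents that add atoms: none
Why: Krapcho dealkoxycarbonylation, in which chloride dealkylates the ethyl ester by SN2 attack to give carboxylate 14, loss of CO2 gives enolate 15 and water protonates it; C3 is then the only epimerisable centre and the DBU hold equilibrates it through the enolate to the thermodynamically preferred trans relation to the fixed C4 centre, which is 3R.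

Step 7
Reactants: 16 (3R,4R)-3-[3-(benzyloxy)-4-methoxybenzyl]-4-(3,4-dimethoxybenzyl)dihydrofuran-2(3H)-one
Product: 17 Prestegane A, (3R,4R)-4-(3,4-dimethoxybenzyl)-3-(3-hydroxy-4-methoxybenzyl)dihydrofuran-2(3H)-one
Conditions: H2 (1 atm), 10% Pd/C, EtOAc–EtOH, rt
Reagents that add atoms: none
Why: Hydrogenolysis of the aryl benzyl ether over Pd/C under neutral conditions should free the ring A phenol without touching the lactone, the methyl ethers or either stereocentre.

**Compound list**

1 | diethyl malonate | CCOC(=O)CC(=O)OCC | starting material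
2 | (R)-epichlorohydrin | ClC[C@H]1CO1 | starting material
3 | sodium alkoxide of diethyl 2-[(2R)-3-chloro-2-hydroxypropyl]malonate | ClC[C@H]([O-])CC(C(=O)OCC)C(=O)OCC.[Na+] | intermediate
4 | diethyl 2-{[(2R)-oxiran-2-yl]methyl}malonate | CCOC(=O)C(C[C@@H]1CO1)C(=O)OCC | intermediate
5 | sodium alkoxide of diethyl (2R)-2-(hydroxymethyl)cyclopropane-1,1-dicarboxylate | [O-]C[C@@H]1CC1(C(=O)OCC)C(=O)OCC.[Na+] | intermediate
6 | ethyl (1S,5R)-2-oxo-3-oxabicyclo[3.1.0]hexane-1-carboxylate | CCOC(=O)[C@]12C[C@H]1COC2=O | intermediate
7 | 4-bromoveratrole (4-bromo-1,2-dimethoxybenzene) | COc1ccc(Br)cc1OC | starting material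
8 | 3,4-dimethoxyphenylmagnesium bromide | COc1ccc([Mg]Br)cc1OC | intermediate
9 | 3-benzyloxy-4-methoxybenzaldehyde (O-benzylisovanillin) | COc1ccc(C=O)cc1OCc1ccccc1 | starting material
10 | (3-benzyloxy-4-methoxyphenyl)methanol | COc1ccc(CO)cc1OCc1ccccc1 | intermediate
11 | 3-benzyloxy-4-methoxybenzyl bromide | COc1ccc(CBr)cc1OCc1ccccc1 | intermediate
12 | bromomagnesium enolate of ethyl (4R)-4-(3,4-dimethoxybenzyl)-2-oxotetrahydrofuran-3-carboxylate | CCOC(=O)C1=C(O[Mg]Br)OC[C@@H]1Cc1ccc(OC)c(OC)c1 | intermediate
13 | ethyl (3R,4R)-3-[3-(benzyloxy)-4-methoxybenzyl]-4-(3,4-dimethoxybenzyl)-2-oxotetrahydrofuran-3-carboxylate (benzyl groups trans) | COc1ccc(C[C@@]2(C(=O)OCC)C(=O)OC[C@@H]2Cc2ccc(OC)c(OC)c2)cc1OCc1ccccc1 | intermediate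
14 | lithium (3R,4R)-3-[3-(benzyloxy)-4-methoxybenzyl]-4-(3,4-dimethoxybenzyl)-2-oxotetrahydrofuran-3-carboxylate | COc1ccc(C[C@@]2(C(=O)[O-])C(=O)OC[C@@H]2Cc2ccc(OC)c(OC)c2)cc1OCc1ccccc1.[Li+] | intermediate
15 | lithium (4R)-3-[3-(benzyloxy)-4-methoxybenzyl]-4-(3,4-dimethoxybenzyl)-4,5-dihydrofuran-2-olate | [Li]OC1=C(Cc2ccc(OC)c(OCc3ccccc3)c2)[C@@H](Cc2ccc(OC)c(OC)c2)CO1 | intermediate
16 | (3R,4R)-3-[3-(benzyloxy)-4-methoxybenzyl]-4-(3,4-dimethoxybenzyl)dihydrofuran-2(3H)-one (O-benzyl prestegane A) | COc1ccc(C[C@H]2C(=O)OC[C@@H]2Cc2ccc(OC)c(OC)c2)cc1OCc1ccccc1 | intermediate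
17 | Prestegane A, (3R,4R)-4-(3,4-dimethoxybenzyl)-3-(3-hydroxy-4-methoxybenzyl)dihydrofuran-2(3H)-one | COc1ccc(C[C@H]2C(=O)OC[C@@H]2Cc2ccc(OC)c(OC)c2)cc1O | target

**Totals and risks**

Total step count: 7. Longest linear sequence: 5 steps (steps 3, 4, 5, 6, 7, from 9).

Steps most likely to fail:

1. Step 5. The chelated bromomagnesium enolate may be benzylated too slowly, while copper couples leftover aryl Grignard reagent with the benzylic bromide, so that mainly protonated opening product is recovered. The fallback sets out from 6 and 8 and separates the two events. The CuI-catalysed opening is run alone (THF, −30 → 0 °C) and quenched with aq. NH4Cl, and ethyl (4R)-4-(3,4-dimethoxybenzyl)-2-oxotetrahydrofuran-3-carboxylate F1 is isolated. Its sodium enolate (NaH, DMF, 0 °C → rt) is then alkylated with 11. The fallback comes back to the route at 13.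

2. Step 6. Chloride may attack the lactone O–CH2 and open the ring in competition with dealkylation of the ethyl ester, and equilibration at C3 may stay incomplete. The fallback sets out from 13 and replaces the dealkylative route by hydrolysis and thermal decarboxylation. KOH in aqueous EtOH at reflux should cleave both the ester and the lactone to dipotassium 2-[3-(benzyloxy)-4-methoxybenzyl]-2-[(2R)-1-(3,4-dimethoxyphenyl)-3-hydroxypropan-2-yl]propanedioate F2. Acidification with HCl should re-close the ring to (4R)-3-[3-(benzyloxy)-4-methoxybenzyl]-4-(3,4-dimethoxybenzyl)-2-oxotetrahydrofuran-3-carboxylic acid F3. Heating F3 in toluene at reflux should expel CO2, and the same DBU hold then settles C3 trans. The fallback comes back to the route at 16.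

3. Step 1. Part of the malonate may displace chloride directly instead of opening the epoxide first, which feeds the mirror-image series and lowers the enantiomeric purity fixed here for the whole route; oligomerisation of the epoxide would lower throughput. The fallback sets out from 1 and reverses the order of the two C–C bond formations on an electrophile of the opposite spatial series. Purchased (R)-glycidol (OC[C@@H]1CO1) is converted with Tf2O and 2,6-lutidine (CH2Cl2, −30 °C) into (S)-oxiran-2-ylmethyl trifluoromethanesulfonate F4, which is used cold. The sodium salt of 1 (NaH, THF, 0 °C → rt) should displace the primary triflate directly, without opening the epoxide, to give the same epoxy malonate 4. This continues through 5 by 3-exo-tet closure and lactonisation. The fallback comes back to the route at 6.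

**Further compounds**

F1 | step 5 | ethyl (4R)-4-(3,4-dimethoxybenzyl)-2-oxotetrahydrofuran-3-carboxylate (C3 epimers) | CCOC(=O)C1C(=O)OC[C@@H]1Cc1ccc(OC)c(OC)c1
F2 | step 6 | dipotassium 2-[3-(benzyloxy)-4-methoxybenzyl]-2-[(2R)-1-(3,4-dimethoxyphenyl)-3-hydroxypropan-2-yl]propanedioate | OC[C@H](Cc1ccc(OC)c(OC)c1)C(Cc1ccc(OC)c(OCc2ccccc2)c1)(C(=O)[O-])C(=O)[O-].[K+].[K+]
F3 | step 6 | (4R)-3-[3-(benzyloxy)-4-methoxybenzyl]-4-(3,4-dimethoxybenzyl)-2-oxotetrahydrofuran-3-carboxylic acid (C3 epimers) | COc1ccc(CC2(C(=O)O)C(=O)OC[C@@H]2Cc2ccc(OC)c(OC)c2)cc1OCc1ccccc1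
F4 | step 1 | (S)-oxiran-2-ylmethyl trifluoromethanesulfonate | FC(F)(F)S(=O)(=O)OC[C@@H]1CO1
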